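The plan rests on the strained cis C4=C5 bond of the nine-membered oxacycle (O–C3–C4=C5–C6–C7–C8–C9–C10). C4 and C5 both enter as electrophilic carbons and are first joined through sulfur. Because C4 is the acidified γ-carbon of the 3(2H)-furanone ring, the resulting ten-membered thiacyclic sulfone should undergo a one-flask Ramberg–Bäcklund reaction that extrudes SO2, creates the cis alkene and contracts the ring by one atom. The precursor already carries the furanone, the trans α-methylene lactone and the tiglate. C10 is bought with (S)-lactic acid and C6 with a four-carbon tosylate; C7 and C8 are relayed from C6 in one chromium-mediated allylation that closes the thiacycle.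

Key step: step 13

Remark on numbering: germacrane-type labels are used: C1 (furanone C=O), C2 (=CH), C3 (O–C=), C4 (carries C15H2O), C5, C6 (lactone O–CH), C7, C8 (ester O–CH), C9 (CH2), C10 (quaternary, C14 methyl), C11=C13 (exocyclic methylene), C12 (lactone C=O).
Assumption: the sulfur-bearing carbon C4 is carried from 12 to 27 as a mixture of epimers (no descriptor in the SMILES); it becomes sp2 in step 13, so both epimers converge.

Step 1
Reactants: 1 (2S,5S)-2-tert-butyl-5-methyl-1,3-dioxolan-4-one; 2 allyl bromide
Product: 4 (2S,5R)-5-allyl-2-tert-butyl-5-methyl-1,3-dioxolan-4-one, via lithium enolate 3 (not isolated)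
Conditions: LiN(iPr)2, THF, −78 °C; then 2, −78 to −30 °C
Reagents that add atoms: lithium diisopropylamide, [Li]N(C(C)C)C(C)C (lithium of intermediate 3 only)
Why: Enolate alkylation with self-regeneration of the stereocentre: the tert-butyl group on the acetal carbon shields one face, so allyl bromide should enter trans to it and replace the original C–H with retention, which sets the quaternary centre that becomes C10.

Step 2
Reactants: 4 (2S,5R)-5-allyl-2-tert-butyl-5-methyl-1,3-dioxolan-4-one
Product: 6 (2S,5R)-2-tert-butyl-5-(2,2-dimethoxyethyl)-5-methyl-1,3-dioxolan-4-one, via aldehyde 5 (not isolated)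
Conditions: O3, CH2Cl2/MeOH, −78 °C; Me2S; then HC(OMe)3, PPTS (cat.), rt
Reagents that add atoms: trimethyl orthoformate, COC(OC)OC (both methoxy groups of 6); ozone, [O-][O+]=O (carbonyl oxygen of intermediate 5 only)
Why: Ozonolysis of the only alkene with reductive work-up, then acetalisation in the same flask under mild acid that should leave the dioxolanone intact, masks C8 as a dimethyl acetal without touching either stereocentre.

Step 3
Reactants: 6 (2S,5R)-2-tert-butyl-5-(2,2-dimethoxyethyl)-5-methyl-1,3-dioxolan-4-one; 7 tert-butyl(but-3-yn-1-yloxy)dimethylsilane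
Product: 9 (3R)-8-[(tert-butyldimethylsilyl)oxy]-3-hydroxy-1,1-dimethoxy-3-methyloct-5-yn-4-one, via lithium acetylide 8 (not isolated)
Conditions: 7, n-BuLi, THF, −78 °C; then 6, −78 °C; then H2O
Reagents that add atoms: n-butyllithium, [Li]CCCC (lithium of intermediate 8 only)
Why: Single addition of an alkynyllithium to the lactone-type carbonyl (acylation of an acetylide): the lithium hemiketal should persist at low temperature and on quenching collapse with loss of pivalaldehyde to unveil the tertiary α'-hydroxy ynone, the quaternary centre being untouched.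

Step 4
Reactants: 9 (3R)-8-[(tert-butyldimethylsilyl)oxy]-3-hydroxy-1,1-dimethoxy-3-methyloct-5-yn-4-one
Product: 10 (2R)-5-{2-[(tert-butyldimethylsilyl)oxy]ethyl}-2-(2,2-dimethoxyethyl)-2-methylfuran-3(2H)-one
Conditions: Ph3PAuNTf2 (cat., monovalent gold), CH2Cl2, rt
Reagents that add atoms: none
Why: π-Acid-catalysed 5-endo-dig hydroalkoxylation (oxa-Michael-type cycloisomerisation) of the α'-hydroxy ynone should close the 3(2H)-furanone with C10 unchanged.

Step 5
Reactants: 10 (2R)-5-{2-[(tert-butyldimethylsilyl)oxy]ethyl}-2-(2,2-dimethoxyethyl)-2-methylfuran-3(2H)-one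
Product: 12 (2R)-5-{1-bromo-2-[(tert-butyldimethylsilyl)oxy]ethyl}-2-(2,2-dimethoxyethyl)-2-methylfuran-3(2H)-one (both C4 epimers), via silyl dienol ether 11 (not isolated)
Conditions: LiN(iPr)2, Me3SiCl, THF, −78 °C; then NBS, −78 to −40 °C
Reagents that add atoms: N-bromosuccinimide, BrN1C(=O)CCC1=O (bromine); chlorotrimethylsilane, C[Si](C)(C)Cl (silyl group of intermediate 11 only)
Why: With C10 quaternary the only acidic position is the γ-methylene C4, so γ-deprotonation and O-silylation should give the exocyclic dienol ether, which NBS brominates at the γ-terminus with return of the furanone (γ-halogenation of a silyl dienol ether); the new C4 centre forms unselectively and is destroyed later.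

Step 6
Reactants: 12 (2R)-5-{1-bromo-2-[(tert-butyldimethylsilyl)oxy]ethyl}-2-(2,2-dimethoxyethyl)-2-methylfuran-3(2H)-one; 13 (2S)-2-hydroxybut-3-en-1-yl 4-methylbenzenesulfonate
Product: 16 (2R)-5-{2-[(tert-butyldimethylsilyl)oxy]-1-{[(2S)-2-hydroxybut-3-en-1-yl]sulfanyl}ethyl}-2-(2,2-dimethoxyethyl)-2-methylfuran-3(2H)-one, via thioacetate 14 (not isolated), via thiol 15 (not isolated)
Conditions: KSAc (potassium thioacetate), DMF, 0 °C; then 13, K2CO3, MeOH, 0 °C to rt
Reagents that add atoms: potassium thioacetate, CC(=O)[S-].[K+] (sulfur)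
Why: SN2 displacement of the activated bromide by thioacetate, in-flask methanolysis to the thiolate and S-alkylation by the primary tosylate (thioether synthesis) should join C4 and C5 through sulfur; carbonate is too weak to ionise the secondary alcohol, so the carbinol centre of 13 (future C6) is carried over unchanged.

Step 7
Reactants: 16 sulfide alcohol; 17 2-(bromomethyl)acrylic acid
Product: 18 (2S)-1-{[sulfanyl-substituted furanone]}but-3-en-2-yl 2-(bromomethyl)acrylate (the C6 ester of 16)
Conditions: 17, DCC, DMAP (cat.), CH2Cl2, −20 to 0 °C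
Reagents that add atoms: none
Why: Steglich esterification of the secondary allylic alcohol at low temperature with only catalytic DMAP should install the bromomethacrylate without touching the configuration at C6.

Step 8
Reactants: 18 bromomethacrylate ester
Product: 19 (5S)-3-(bromomethyl)-5-(sulfanylmethyl)furan-2(5H)-one carrying the furanone acetal on sulfur (bromomethyl butenolide)
Conditions: second-generation Grubbs catalyst (H2IMes)(PCy3)Cl2Ru=CHPh (cat.), toluene, 80 °C, dilute
Reagents that add atoms: none
Why: Ring-closing metathesis between the vinyl group and the 1,1-disubstituted acrylate should close the five-membered butenolide with loss of ethylene, turning the ester into a cyclic allylic bromide whose ring geometry is fixed; C6 is not affected.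

Step 9
Reactants: 19 bromomethyl butenolide acetal
Product: 20 bromomethyl butenolide aldehyde (C8 aldehyde)
Conditions: In(OTf)3 (cat.), acetone/H2O, rt
Reagents that add atoms: water, O (aldehyde oxygen)
Why: Lewis-acid-catalysed acetal hydrolysis under near-neutral conditions should spare the silyl ether and the allylic bromide; the β-oxygenated aldehyde is used at once because base would eliminate the furanone oxygen.

Step 10
Reactants: 20 bromomethyl butenolide aldehyde
Product: 22 macrocyclic sulfide alcohol (ten-membered ring O–C3–C4–S–C5–C6–C7–C8–C9–C10, bridged by the furanone, trans-fused at C6–C7 to the α-methylene-γ-butyrolactone, free 8-OH, C6/C7/C8/C10 as in the target), via allylchromium species 21 (not isolated)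
Conditions: CrCl2, THF/DMF, rt, slow addition at high dilution
Reagents that add atoms: chromium dichloride, Cl[Cr]Cl (metal and chlorides of intermediate 21 only)
Why: Intramolecular Nozaki–Hiyama (Barbier-type) allylation: divalent chromium converts the allylic bromide into 21, whose γ-carbon C7 should add to the aldehyde through a closed chair transition state, attack anti to the C5 arm on the butenolide setting C7 trans to C6, the ring-fixed allyl geometry setting C8 anti to C7, and the exocyclic methylene lactone emerging directly.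

Step 11
Reactants: 22 macrocyclic sulfide alcohol; 23 tigloyl chloride [(E)-2-methylbut-2-enoyl chloride]
Product: 24 macrocyclic sulfide 8-O-tiglate
Conditions: 23, pyridine, DMAP (cat.), CH2Cl2, 0 °C to rt
Reagents that add atoms: none
Why: Acylation (nucleophilic catalysis) of the only free hydroxyl; pyridine is too weak a base to form the vinylketene, so the E geometry of the tiglate should be kept.

Step 12
Reactants: 24 macrocyclic sulfide 8-O-tiglate
Product: 25 macrocyclic sulfone (S between C4 and C5)
Conditions: mCPBA (2.2 equiv), CH2Cl2, 0 °C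
Reagents that add atoms: 3-chloroperbenzoic acid, OOC(=O)c1cccc(Cl)c1 (both sulfone oxygens)
Why: Electrophilic oxidation of the sulfide to the sulfone; the methylene lactone, tiglate and furanone alkenes are electron-poor and should not be epoxidised.

Step 13
Reactants: 25 macrocyclic sulfone
Product: 28 15-O-(tert-butyldimethylsilyl)lychnophorolide B, via α-bromo sulfone 26 (not isolated), via episulfone 27 (not isolated)
Conditions: KOH/Al2O3, CBr2F2, t-BuOH/CH2Cl2, 0 °C to rt
Reagents that add atoms: dibromodifluoromethane, FC(F)(Br)Br (bromine of intermediate 26 only; nothing is left in 28)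
Why: Hydroxide on alumina should first remove the most acidic proton, at C4 (α to the sulfone and γ to the furanone carbonyl), and the carbanion is brominated by CBr2F2 to give 26; deprotonation at C5 then triggers 1,3-displacement of bromide to episulfone 27, which loses SO2 in a stereospecific cheletropic step to leave the C4=C5 double bond. The closest known reaction type is the in situ halogenative Ramberg–Bäcklund ring contraction of cyclic sulfones to medium-ring cycloalkenes. The only ring closed is the transient three-membered thiirane dioxide, by 3-exo-tet attack of the C5 carbanion on C4; the nine-membered oxacycle is not closed but arises from the ten-membered ring by loss of sulfur. No stereocentre is created: both C4 epimers converge, and the alkene geometry (C3 and C6 cis) is dictated by the ring, because only the cis-fused episulfone can be spanned by the remaining seven atoms. The step needs ring closure of the C5 carbanion to outrun β-elimination of the C6 lactone oxygen and of the C15 silyloxy group; the tertiary, doubly activated C4–Br bond, the low temperature and the heterogeneous base are relied on for this, and the esters, the silyl ether and the electron-poor alkenes should survive.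

Step 14
Reactants: 28 15-O-(tert-butyldimethylsilyl)lychnophorolide B
Product: 29 lychnophorolide B
Conditions: HF·pyridine, THF/pyridine, 0 °C to rt
Reagents that add atoms: none
Why: Fluoride-mediated cleavage of the primary allylic silyl ether under buffered, weakly acidic conditions should spare the methylene lactone, the tiglate and the dienone.

Compound list
1 | (2S,5S)-2-tert-butyl-5-methyl-1,3-dioxolan-4-one (cis pivalaldehyde acetal of (S)-lactic acid) | C[C@@H]1O[C@H](C(C)(C)C)OC1=O | starting material
2 | allyl bromide | C=CCBr | starting material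
3 | lithium enolate of 1 | CC1=C(O[Li])O[C@@H](C(C)(C)C)O1 | intermediate (not isolated)
4 | (2S,5R)-5-allyl-2-tert-butyl-5-methyl-1,3-dioxolan-4-one | C[C@]1(CC=C)O[C@H](C(C)(C)C)OC1=O | intermediate
5 | 2-[(2S,4R)-2-tert-butyl-4-methyl-5-oxo-1,3-dioxolan-4-yl]acetaldehyde | C[C@]1(CC=O)O[C@H](C(C)(C)C)OC1=O | intermediate (not isolated)
6 | (2S,5R)-2-tert-butyl-5-(2,2-dimethoxyethyl)-5-methyl-1,3-dioxolan-4-one | C[C@]1(CC(OC)OC)O[C@H](C(C)(C)C)OC1=O | intermediate
7 | tert-butyl(but-3-yn-1-yloxy)dimethylsilane | C#CCCO[Si](C)(C)C(C)(C)C | starting material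
8 | lithium acetylide of 7 | [Li]C#CCCO[Si](C)(C)C(C)(C)C | intermediate (not isolated)
9 | (3R)-8-[(tert-butyldimethylsilyl)oxy]-3-hydroxy-1,1-dimethoxy-3-methyloct-5-yn-4-one | CC(C)(C)[Si](C)(C)OCCC#CC(=O)[C@@](C)(CC(OC)OC)O | intermediate
10 | (2R)-5-{2-[(tert-butyldimethylsilyl)oxy]ethyl}-2-(2,2-dimethoxyethyl)-2-methylfuran-3(2H)-one | CC(C)(C)[Si](C)(C)OCCC1=CC(=O)[C@@](C)(CC(OC)OC)O1 | intermediate
11 | trimethylsilyl dienol ether of 10 (exocyclic C3=C4, 1-silyloxy C1=C2) | CC(C)(C)[Si](C)(C)OCC=C1C=C(O[Si](C)(C)C)[C@@](C)(CC(OC)OC)O1 | intermediate (not isolated)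
12 | (2R)-5-{1-bromo-2-[(tert-butyldimethylsilyl)oxy]ethyl}-2-(2,2-dimethoxyethyl)-2-methylfuran-3(2H)-one, C4 epimers | CC(C)(C)[Si](C)(C)OCC(Br)C1=CC(=O)[C@@](C)(CC(OC)OC)O1 | intermediate
13 | (2S)-2-hydroxybut-3-en-1-yl 4-methylbenzenesulfonate | C=C[C@H](O)COS(=O)(=O)c1ccc(C)cc1 | starting material
14 | S-thioacetate from 12 (acetylthio group at C4) | CC(=O)SC(CO[Si](C)(C)C(C)(C)C)C1=CC(=O)[C@@](C)(CC(OC)OC)O1 | intermediate (not isolated)
15 | C4 thiol from 14 (present as its potassium thiolate) | SC(CO[Si](C)(C)C(C)(C)C)C1=CC(=O)[C@@](C)(CC(OC)OC)O1 | intermediate (not isolated)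
16 | (2R)-5-{2-[(tert-butyldimethylsilyl)oxy]-1-{[(2S)-2-hydroxybut-3-en-1-yl]sulfanyl}ethyl}-2-(2,2-dimethoxyethyl)-2-methylfuran-3(2H)-one | C=C[C@H](O)CSC(CO[Si](C)(C)C(C)(C)C)C1=CC(=O)[C@@](C)(CC(OC)OC)O1 | intermediate
17 | 2-(bromomethyl)acrylic acid | C=C(CBr)C(=O)O | starting material
18 | 2-(bromomethyl)acrylate ester of 16 at the C6 hydroxyl | C=C[C@H](OC(=O)C(=C)CBr)CSC(CO[Si](C)(C)C(C)(C)C)C1=CC(=O)[C@@](C)(CC(OC)OC)O1 | intermediate
19 | (5S)-3-(bromomethyl)-5-(sulfanylmethyl)furan-2(5H)-one bearing the furanone dimethyl acetal on sulfur | BrCC1=C[C@@H](CSC(CO[Si](C)(C)C(C)(C)C)C2=CC(=O)[C@@](C)(CC(OC)OC)O2)OC1=O | intermediate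
20 | aldehyde from 19 (C8 aldehyde) | BrCC1=C[C@@H](CSC(CO[Si](C)(C)C(C)(C)C)C2=CC(=O)[C@@](C)(CC=O)O2)OC1=O | intermediate
21 | allylchromium dichloride from 20 (trivalent chromium on C13) | Cl[Cr](Cl)CC1=C[C@@H](CSC(CO[Si](C)(C)C(C)(C)C)C2=CC(=O)[C@@](C)(CC=O)O2)OC1=O | intermediate (not isolated)
22 | macrocyclic sulfide alcohol (ten-membered thia-ring, furanone bridge, trans α-methylene lactone, 8-OH) | C=C1C(=O)O[C@@H]2CSC(CO[Si](C)(C)C(C)(C)C)C3=CC(=O)[C@@](C)(C[C@H](O)[C@@H]12)O3 | intermediate
23 | tigloyl chloride [(E)-2-methylbut-2-enoyl chloride] | C/C=C(\C)C(=O)Cl | starting material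
24 | macrocyclic sulfide 8-O-tiglate | C=C1C(=O)O[C@@H]2CSC(CO[Si](C)(C)C(C)(C)C)C3=CC(=O)[C@@](C)(C[C@H](OC(=O)/C(C)=C/C)[C@@H]12)O3 | intermediate
25 | macrocyclic sulfone 8-O-tiglate | C=C1C(=O)O[C@@H]2CS(=O)(=O)C(CO[Si](C)(C)C(C)(C)C)C3=CC(=O)[C@@](C)(C[C@H](OC(=O)/C(C)=C/C)[C@@H]12)O3 | intermediate
26 | α-bromo sulfone (bromine on C4) | C=C1C(=O)O[C@@H]2CS(=O)(=O)C(Br)(CO[Si](C)(C)C(C)(C)C)C3=CC(=O)[C@@](C)(C[C@H](OC(=O)/C(C)=C/C)[C@@H]12)O3 | intermediate (not isolated)
27 | episulfone (thiirane 1,1-dioxide across C4–C5, C3 and C6 cis) | C=C1C(=O)O[C@@H]2C4C(CO[Si](C)(C)C(C)(C)C)(S4(=O)=O)C3=CC(=O)[C@@](C)(C[C@H](OC(=O)/C(C)=C/C)[C@@H]12)O3 | intermediate (not isolated)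
28 | 15-O-(tert-butyldimethylsilyl)lychnophorolide B | C=C1C(=O)O[C@@H]2/C=C(/CO[Si](C)(C)C(C)(C)C)C3=CC(=O)[C@@](C)(C[C@H](OC(=O)/C(C)=C/C)[C@@H]12)O3 | intermediate
29 | lychnophorolide B | C=C1C(=O)O[C@@H]2/C=C(/CO)C3=CC(=O)[C@@](C)(C[C@H](OC(=O)/C(C)=C/C)[C@@H]12)O3 | target

Total step count: 14. Longest linear sequence: 14 steps (1 to 29); 2, 7, 13, 17 and 23 are bought.

Steps most likely to fail

Step 13. The C5 α-sulfonyl carbanion may expel the C6 lactone carboxylate by β-elimination faster than it closes onto C4, and re-addition could scramble C6. The fallback removes the leaving group instead of changing the base. It sets out from 22, which is silylated at the 8-hydroxyl (Et3SiCl, imidazole) to the triethylsilyl ether F1 and oxidised with mCPBA to the sulfone F2. The contraction is then run in aqueous hydroxide (KOH, CCl4, t-BuOH/H2O), where the lactone is first opened in the flask to the potassium hydroxy carboxylate F3, whose C6 hydroxyl is not a leaving group. One-flask chlorination and contraction should give the ring-contracted carboxylate F4, and mild acidification re-closes the lactone onto the only free hydroxyl to give F5. PPTS in methanol removes the triethylsilyl group in the presence of the primary tert-butyldimethylsilyl ether to give the alcohol F6, and acylation with 23 (pyridine, DMAP) returns to the route at 28.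

Step 10. Intermolecular allylation may outrun closure of the ten-membered ring, or a non-chair pathway may erode the trans/anti relay. The fallback replaces the reductive metal-mediated allylation by an allylboration that needs no reductant. It sets out from 19, which is borylated at the allylic bromide (Pd2(dba)3, zerovalent palladium, B2pin2, toluene) to the allylboronate F7. Hydrolysis of the acetal with In(OTf)3 in wet acetone gives the aldehyde F8, which on warming at high dilution should cyclise by intramolecular allylboration through the same closed chair transition state. Aqueous work-up of the borate returns to the route at 22.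

Step 8. The β-thioether may sequester the ruthenium carbene as a five-membered chelate and stall turnover at the hindered bromomethacrylate. The fallback takes the donor sulfur away before metathesis and reorders the sequence. It sets out from 18, which is oxidised with mCPBA to the sulfone ester F9 and then closed by the same metathesis to the bromomethyl butenolide F10. Acetal hydrolysis (In(OTf)3, wet acetone) gives the aldehyde F11, and a zinc-mediated Barbier macrocyclisation (Zn, aq NH4Cl/THF, high dilution, tolerant of the acidic C4–H) gives the macrocyclic sulfone alcohol F12. Acylation with 23 returns to the route at 25.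

Further compounds
F1 | step 13 | 8-O-triethylsilyl ether of 22 | C=C1C(=O)O[C@@H]2CSC(CO[Si](C)(C)C(C)(C)C)C3=CC(=O)[C@@](C)(C[C@H](O[Si](CC)(CC)CC)[C@@H]12)O3
F2 | step 13 | sulfone of F1 | C=C1C(=O)O[C@@H]2CS(=O)(=O)C(CO[Si](C)(C)C(C)(C)C)C3=CC(=O)[C@@](C)(C[C@H](O[Si](CC)(CC)CC)[C@@H]12)O3
F3 | step 13 | potassium hydroxy carboxylate from lactone opening of F2 | C=C(C(=O)[O-])[C@H]2[C@H](O)CS(=O)(=O)C(CO[Si](C)(C)C(C)(C)C)C3=CC(=O)[C@@](C)(C[C@@H]2O[Si](CC)(CC)CC)O3.[K+]
F4 | step 13 | ring-contracted potassium hydroxy carboxylate (C4=C5 formed) | C=C(C(=O)[O-])[C@H]2[C@H](O)/C=C(/CO[Si](C)(C)C(C)(C)C)C3=CC(=O)[C@@](C)(C[C@@H]2O[Si](CC)(CC)CC)O3.[K+]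
F5 | step 13 | ring-contracted lactone, 8-O-triethylsilyl, 15-O-tert-butyldimethylsilyl | C=C1C(=O)O[C@@H]2/C=C(/CO[Si](C)(C)C(C)(C)C)C3=CC(=O)[C@@](C)(C[C@H](O[Si](CC)(CC)CC)[C@@H]12)O3
F6 | step 13 | ring-contracted lactone, 8-hydroxy, 15-O-tert-butyldimethylsilyl | C=C1C(=O)O[C@@H]2/C=C(/CO[Si](C)(C)C(C)(C)C)C3=CC(=O)[C@@](C)(C[C@H](O)[C@@H]12)O3
F7 | step 10 | pinacol allylboronate from 19 (boron on C13, acetal intact) | CC1(C)OB(CC2=C[C@@H](CSC(CO[Si](C)(C)C(C)(C)C)C3=CC(=O)[C@@](C)(CC(OC)OC)O3)OC2=O)OC1(C)C
F8 | step 10 | pinacol allylboronate aldehyde | CC1(C)OB(CC2=C[C@@H](CSC(CO[Si](C)(C)C(C)(C)C)C3=CC(=O)[C@@](C)(CC=O)O3)OC2=O)OC1(C)C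
F9 | step 8 | sulfone of ester 18 | C=C[C@H](OC(=O)C(=C)CBr)CS(=O)(=O)C(CO[Si](C)(C)C(C)(C)C)C1=CC(=O)[C@@](C)(CC(OC)OC)O1
F10 | step 8 | sulfone bromomethyl butenolide acetal | BrCC1=C[C@@H](CS(=O)(=O)C(CO[Si](C)(C)C(C)(C)C)C2=CC(=O)[C@@](C)(CC(OC)OC)O2)OC1=O
F11 | step 8 | sulfone bromomethyl butenolide aldehyde | BrCC1=C[C@@H](CS(=O)(=O)C(CO[Si](C)(C)C(C)(C)C)C2=CC(=O)[C@@](C)(CC=O)O2)OC1=O
F12 | step 8 | macrocyclic sulfone alcohol (8-OH) | C=C1C(=O)O[C@@H]2CS(=O)(=O)C(CO[Si](C)(C)C(C)(C)C)C3=CC(=O)[C@@](C)(C[C@H](O)[C@@H]12)O3
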